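**Plan** (guaiane numbering)
- **Cuts:** The O8 and O9 acyl groups come off first, then the C10=C14 enol ether, which is carried as a C14 methyl acetal. The lactone ring is cut at C12 (carbon monoxide) and at C7–C11 (ethyne). O9, O6 and the O4–C14 bond are then removed, which leaves a hydroazulene whose ring B is cut at C9–C10 and C5–C6.
- **Enabling feature:** Ring B is a cycloheptane with the one-carbon branch C14 on C10 and oxygen on C8, and its C10–C1–C5 edge belongs to ring A. C14–C10–C1=C5 therefore corresponds to an ester-bearing cyclopentenyl carbene, and C9=C8(O)–C7=C6 to a 2-silyloxybutadiene.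
- **Forward order:** Ring A forms by alkylidene carbene C–H insertion and ring B by cyclopropanation/Cope ring expansion. The oxygen-bridge ring (O4–C14) forms by acetal closure and the lactone ring by cyclocarbonylation. Acylation and unmasking follow.
- **Stereochemistry:** C4 comes from (R)-butane-1,2,4-triol acetonide through a retentive C–H insertion. C5 comes from the chiral dirhodium catalyst, reinforced by C4. C1 is set by equilibration, because only the 1α-H epimer can close the bridge. C6, C7, C9, C10 and C8 are set by attack on the convex α face of the bridged tricycle.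

Key step: step 8

Assumption: C14 of the lactol and methyl acetals (19–34) forms as a mixture of epimers that converge in step 22, so this centre is left open in names and SMILES. α/β refer to the usual guaianolide drawing, in which H-1, H-5 and H-7 of the target are α.

Step 1
Reactants: 1 (R)-2-(2,2-dimethyl-1,3-dioxolan-4-yl)ethanol
Product: 2 (R)-4-(2-iodoethyl)-2,2-dimethyl-1,3-dioxolane
Conditions: I2, PPh3, imidazole, CH2Cl2, 0 → 23 °C
Reagents that add atoms: iodine, SMILES II
Why: The Appel-type iodination of a primary alcohol runs under neutral conditions, so the acetonide and the stereocentre that will become C4 should be untouched.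

Step 2
Reactants: 2 (R)-4-(2-iodoethyl)-2,2-dimethyl-1,3-dioxolane; 3 2-[(tert-butyldimethylsilyl)oxy]-N-methoxy-N-methylacetamide
Product: 5 1-[(tert-butyldimethylsilyl)oxy]-4-[(R)-2,2-dimethyl-1,3-dioxolan-4-yl]butan-2-one, via organolithium 4 (not isolated)
Conditions: t-BuLi (2.1 equiv), Et2O/pentane, −78 °C; then 3, −78 → 0 °C; aq NH4Cl
Reagents that add atoms: none
Why: Lithium–iodine exchange gives a γ-alkoxy organolithium that has no β-leaving group, and the Weinreb ketone synthesis should stop at the ketone because the chelated adduct collapses only on work-up.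

Step 3
Reactants: 5 1-[(tert-butyldimethylsilyl)oxy]-4-[(R)-2,2-dimethyl-1,3-dioxolan-4-yl]butan-2-one
Product: 7 tert-butyl{[(5S)-2,2-dimethyl-1,3-dioxaspiro[4.4]non-6-en-7-yl]methoxy}dimethylsilane, via alkylidene carbene 6 (not isolated)
Conditions: Me3SiCHN2, n-BuLi, THF, −78 → 0 °C
Reagents that add atoms: (trimethylsilyl)diazomethane, SMILES C[Si](C)(C)C=[N+]=[N-]
Why: Addition of lithiated Me3SiCHN2 to the ketone, Peterson-type loss of Me3SiOLi and loss of N2 (the ketone variant of the Colvin reaction) should give the alkylidene carbene, whose concerted 1,5 C–H insertion into the oxygen-activated dioxolane methine is known for this substrate class to go with retention, so ring A closes (C5–C4) with C4 quaternary and S, while the silyloxymethyl arm offers no 1,5 C–H bond.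

Step 4
Reactants: 7 tert-butyl{[(5S)-2,2-dimethyl-1,3-dioxaspiro[4.4]non-6-en-7-yl]methoxy}dimethylsilane
Product: 8 [(5S)-2,2-dimethyl-1,3-dioxaspiro[4.4]non-6-en-7-yl]methanol
Conditions: Bu4NF, THF, 0 → 23 °C
Reagents that add atoms: none
Why: Fluoride-induced cleavage of the primary allylic silyl ether is a standard deprotection that leaves the acetonide alone.

Step 5
Reactants: 8 [(5S)-2,2-dimethyl-1,3-dioxaspiro[4.4]non-6-en-7-yl]methanol
Product: 9 [(5S)-2,2-dimethyl-1,3-dioxaspiro[4.4]non-6-en-7-yl]methyl methyl carbonate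
Conditions: ClCO2Me, pyridine, CH2Cl2, 0 °C
Reagents that add atoms: methyl chloroformate, SMILES COC(=O)Cl
Why: Acylation of the primary allylic alcohol with a chloroformate gives the carbonate that zerovalent palladium can ionise in the next step.

Step 6
Reactants: 9 [(5S)-2,2-dimethyl-1,3-dioxaspiro[4.4]non-6-en-7-yl]methyl methyl carbonate
Product: 10 methyl 2-[(5S)-2,2-dimethyl-1,3-dioxaspiro[4.4]non-6-en-7-yl]acetate
Conditions: Pd(OAc)2 (2 mol %), PPh3 (8 mol %), CO (20 atm), THF, 50 °C
Reagents that add atoms: carbon monoxide, SMILES [C-]#[O+]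
Why: In this palladium-catalysed decarboxylative carbonylation of an allylic carbonate, ionisation to the π-allyl complex, loss of CO2, CO insertion at the unhindered primary terminus C10 and capture by the liberated methoxide should give the β,γ-unsaturated ester without touching C4.

Step 7
Reactants: 10 methyl 2-[(5S)-2,2-dimethyl-1,3-dioxaspiro[4.4]non-6-en-7-yl]acetate
Product: 11 methyl 2-diazo-2-[(5S)-2,2-dimethyl-1,3-dioxaspiro[4.4]non-6-en-7-yl]acetate
Conditions: 4-acetamidobenzenesulfonyl azide, DBU, MeCN, 0 → 23 °C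
Reagents that add atoms: 4-acetamidobenzenesulfonyl azide, SMILES CC(=O)Nc1ccc(cc1)S(=O)(=O)N=[N+]=[N-]
Why: Regitz diazo transfer to the doubly activated (allylic and α-ester) C10 methylene is the standard entry to vinyldiazoacetates, and at 0 °C capture of the dienolate by the sulfonyl azide should outrun vinylogous loss of the C4 alkoxide.

Step 8
Reactants: 11 methyl 2-diazo-2-[(5S)-2,2-dimethyl-1,3-dioxaspiro[4.4]non-6-en-7-yl]acetate; 12 2-(trimethylsilyloxy)buta-1,3-diene
Product: 14 methyl 4β,15-(isopropylidenedioxy)-8-(trimethylsilyloxy)-11,12,13-trinorguaia-1(10),7-dien-14-oate (5α-H), via cis-divinylcyclopropane 13 (not isolated)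
Conditions: Rh2(R-DOSP)4 (1 mol %), 12 (4 equiv), hexanes, −20 °C, slow addition of 11; then 40 °C
Reagents that add atoms: none
Why: Rh2(R-DOSP)4 (divalent rhodium) expels N2 from 11 to give a donor–acceptor carbenoid at C10, which adds in a concerted, asynchronous way to the C8=C9 silyloxy alkene of 12 (bonds C9–C10 and C8–C10) to give the cis-divinylcyclopropane 13, and 13 undergoes a boat [3,3] shift that forms C5–C6, breaks C8–C10 and leaves the C1=C10 enoate and the C7=C8 silyl enol ether. The closest known reaction type is the tandem cyclopropanation/Cope rearrangement (formal [4+3] cycloaddition) of cyclic vinyldiazoacetates with oxygenated dienes. Ring B is closed by strain-driven sigmatropic expansion of the three-membered ring to a seven-membered one, so no end-to-end cyclisation is involved and both new ring alkenes are necessarily cis. The one new stereocentre that persists, C5, copies the configuration of C10 and C8 in 13 (1R,2S), which is fixed by the chiral carboxylate ligands, because the boat geometry lets C6 reach only one face of C1=C5; that face carries O4 and not the bulkier C15 methylene of the spiro acetonide, so catalyst and substrate should be matched and C6 ends cis to O4. Three selectivities are needed: attack at the silyloxy alkene and not at the vinyl group, secured by the oxygen donor that makes C9 the most nucleophilic terminus; reaction at the carbenoid carbon and not at the vinylogous carbon C5, secured by the quaternary C4 next to C5 and by the hydrocarbon solvent; and a cis relation of the cyclopentenyl and vinyl groups, which follows from the usual preference of the carbenoid donor group to end up syn to the unsaturated substituent of the alkene.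

Step 9
Reactants: 14 methyl 4β,15-(isopropylidenedioxy)-8-(trimethylsilyloxy)-11,12,13-trinorguaia-1(10),7-dien-14-oate (5α-H)
Product: 15 4β,15-(isopropylidenedioxy)-8-(trimethylsilyloxy)-11,12,13-trinorguaia-1(10),7-dien-14-ol (5α-H)
Conditions: i-Bu2AlH (2.5 equiv), CH2Cl2, −78 °C; aq potassium sodium tartrate
Reagents that add atoms: none
Why: Reduction of the conjugated ester with i-Bu2AlH gives the allylic alcohol by 1,2-addition, and neither the silyl enol ether nor the acetonide is reducible under these conditions.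

Step 10
Reactants: 15 4β,15-(isopropylidenedioxy)-8-(trimethylsilyloxy)-11,12,13-trinorguaia-1(10),7-dien-14-ol (5α-H)
Product: 17 4β,15-(isopropylidenedioxy)-8-oxo-11,12,13-trinorguaia-1(10),6-dien-14-al (5α-H), via silyl enol ether enal 16 (not isolated)
Conditions: IBX (3 equiv), 4-methoxypyridine N-oxide (3 equiv), DMSO, 25 °C
Reagents that add atoms: none
Why: IBX oxidises the primary allylic alcohol to the enal and, as its N-oxide complex, dehydrogenates the trimethylsilyl enol ether towards C6 (a metal-free counterpart of the Saegusa–Ito oxidation), so the position of the enone is dictated by the enol ether delivered in step 8.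

Step 11
Reactants: 17 4β,15-(isopropylidenedioxy)-8-oxo-11,12,13-trinorguaia-1(10),6-dien-14-al (5α-H)
Product: 20 4β,14-epoxy-15-hydroxy-14-methoxy-11,12,13-trinorguaia-6,9-dien-8-one (1α,5α-H), via dihydroxy enal 18 (not isolated), via lactol 19 (not isolated)
Conditions: TsOH·H2O (20 mol %), MeOH, 23 → 45 °C
Reagents that add atoms: methanol, SMILES CO
Why: Acetonide methanolysis, acid-catalysed migration of the β,γ double bond C1=C10 into conjugation with the C8 ketone through the dienol and intramolecular acetalisation are all reversible, so C1 equilibrates and only the 1α-H epimer, whose C10–C14 arm is cis to the 4β-hydroxyl, should be drained into the six-membered methyl acetal, in which C1 and C5 can no longer enolise because of Bredt's rule.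

Step 12
Reactants: 20 4β,14-epoxy-15-hydroxy-14-methoxy-11,12,13-trinorguaia-6,9-dien-8-one (1α,5α-H)
Product: 21 15-(tert-butyldimethylsilyloxy)-4β,14-epoxy-14-methoxy-11,12,13-trinorguaia-6,9-dien-8-one (1α,5α-H)
Conditions: t-BuMe2SiCl, imidazole, DMF, 23 °C
Reagents that add atoms: tert-butyldimethylsilyl chloride, SMILES CC(C)(C)[Si](C)(C)Cl
Why: Standard silylation of the only free hydroxyl protects C15–OH for the later acylation steps.

Step 13
Reactants: 21 15-(tert-butyldimethylsilyloxy)-4β,14-epoxy-14-methoxy-11,12,13-trinorguaia-6,9-dien-8-one (1α,5α-H)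
Product: 22 the 7-iodo derivative of 21
Conditions: I2, pyridine, CH2Cl2, 23 °C
Reagents that add atoms: iodine, SMILES II
Why: α-Iodination of an enone by the pyridine/iodine addition–elimination sequence (Baylis–Hillman-type activation) should occur only at C7, because pyridine can add to the unsubstituted β-carbon C6 but not to the fully substituted C10.

Step 14
Reactants: 22 the 7-iodo derivative of 21; 23 ethynyltrimethylsilane
Product: 24 the 7-[(trimethylsilyl)ethynyl] dienone (alkyne carbons C11 and C13)
Conditions: PdCl2(PPh3)2 (5 mol %), CuI (10 mol %), i-Pr2NH, THF, 0 °C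
Reagents that add atoms: none
Why: Sonogashira coupling of α-iodoenones with terminal alkynes is well established at or below room temperature and brings in C11 and C13.

Step 15
Reactants: 24 the 7-[(trimethylsilyl)ethynyl] dienone
Product: 26 6α-hydroxy-7β-[(trimethylsilyl)ethynyl] 9-en-8-one (6β,7α-H), via C6 boronate 25 (not isolated)
Conditions: B2pin2, CuCl (5 mol %), DPEphos (5 mol %), NaOt-Bu (8 mol %), MeOH (2 equiv), THF, 0 °C; then NaBO3·4H2O, THF/H2O, 0 → 23 °C
Reagents that add atoms: bis(pinacolato)diboron, SMILES CC1(C)OB(OC1(C)C)B1OC(C)(C)C(C)(C)O1; sodium perborate, SMILES [Na+].[Na+].O[B-]1(O)OO[B-](O)(O)OO1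
Why: Copper-catalysed conjugate borylation of an enone should place boron on the unhindered β-carbon C6 (C10 is fully substituted) from the convex α face, methanol protonates the copper enolate so that the epimerisable C7 carries the alkynyl group trans (β) to boron, and perborate oxidation replaces boron by hydroxyl with retention.

Step 16
Reactants: 26 6α-hydroxy-7β-[(trimethylsilyl)ethynyl] 9-en-8-one
Product: 28 6α,9α-dihydroxy-7β-[(trimethylsilyl)ethynyl] 8-ketone (10α-H), via C9 hydroperoxide 27 (not isolated)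
Conditions: Mn(dpm)3 (10 mol %), PhSiH3 (2 equiv), O2 (1 atm), i-PrOH/CH2Cl2, 0 → 23 °C; then P(OEt)3
Reagents that add atoms: dioxygen, SMILES O=O
Why: In this Mukaiyama-type hydrogen-atom-transfer reduction–oxygenation of an enone the manganese hydride should deliver hydrogen to the bridgehead C10 from its only open (α) face, O2 should trap the C9 α-keto radical on the same convex face, P(OEt)3 reduces the hydroperoxide, and the silylalkyne is inert.

Step 17
Reactants: 28 6α,9α-dihydroxy-7β-[(trimethylsilyl)ethynyl] 8-ketone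
Product: 29 7β-ethynyl-6α,9α-dihydroxy 8-ketone
Conditions: AgNO3 (10 mol %), acetone/H2O, 23 °C
Reagents that add atoms: none
Why: Silver-catalysed protiodesilylation of an alkynylsilane is neutral and selective, so the silyl ether, the aldol unit and the α-ketol should survive.

Step 18
Reactants: 29 7β-ethynyl-6α,9α-dihydroxy 8-ketone
Product: 30 15-(tert-butyldimethylsilyloxy)-4β,14-epoxy-9α-hydroxy-14-methoxy-8-oxoguai-11(13)-en-12,6α-olide (1α,5α,7α,10α-H)
Conditions: PdCl2 (10 mol %), thiourea (20 mol %), CO (1 atm), acetone, 50 °C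
Reagents that add atoms: carbon monoxide, SMILES [C-]#[O+]
Why: Palladium-catalysed cyclocarbonylation of a homopropargylic alcohol (alkoxycarbonylpalladium formed at O6, 5-exo addition across the alkyne, protonolysis) gives the α-methylene-γ-butyrolactone directly under neutral conditions, the trans ring fusion follows from the 6α-O/7β-C relation set in step 15, and the 9-hydroxyl could only form a slower six-membered ring.

Step 19
Reactants: 30 the 9α-hydroxy-8-oxo lactone
Product: 31 the 9α-acetoxy-8-oxo lactone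
Conditions: Ac2O, pyridine, DMAP (5 mol %), CH2Cl2, 0 °C
Reagents that add atoms: acetic anhydride, SMILES CC(=O)OC(C)=O
Why: Standard acetylation of the only free hydroxyl installs the C9 acetate under conditions too weakly basic to epimerise C7 or C9 or to trigger β-elimination of the lactone oxygen.

Step 20
Reactants: 31 the 9α-acetoxy-8-oxo lactone
Product: 32 the 9α-acetoxy-8β-hydroxy lactone (8α-H)
Conditions: NaBH4, CeCl3·7H2O, MeOH/THF, −78 °C
Reagents that add atoms: none
Why: In the Luche reduction hydride should arrive from the convex α face, since the β face is covered by the C7–C11 bond of the lactone and by the O4–C14 bridge, which gives the 8β-alcohol, while cerium suppresses conjugate reduction of the α-methylene lactone and the low temperature suppresses acetyl migration.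

Step 21
Reactants: 32 the 9α-acetoxy-8β-hydroxy lactone; 33 angelic acid
Product: 34 the 9α-acetoxy-8β-angeloyloxy lactone methyl acetal
Conditions: 33, 2,4,6-Cl3C6H2COCl, Et3N, toluene, 23 °C; then 32, 80 °C
Reagents that add atoms: none
Why: Yamaguchi esterification through the mixed 2,4,6-trichlorobenzoic anhydride is the established way to acylate hindered secondary alcohols with angelic acid without Z to E isomerisation to the tiglate.

Step 22
Reactants: 34 the 9α-acetoxy-8β-angeloyloxy lactone methyl acetal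
Product: 35 the 15-O-(tert-butyldimethylsilyl) ether of the target
Conditions: Me3SiOTf (1.5 equiv), i-Pr2NEt (3 equiv), CH2Cl2, −40 → 0 °C
Reagents that add atoms: none
Why: In this silyl triflate/tertiary amine-promoted elimination of an acetal to an enol ether Me3SiOTf ionises the exocyclic C14–OMe bond and the amine removes H-10, the only β-hydrogen of the oxocarbenium ion, so that C10=C14 should form while the excess base keeps the new allylic acetate from ionising.

Step 23
Reactants: 35 the 15-O-(tert-butyldimethylsilyl) ether of the target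
Product: 36 CNP0073339.2
Conditions: Bu4NF, AcOH, THF, 0 °C
Reagents that add atoms: none
Why: Buffered fluoride removes the primary silyl ether without acid, which the enol ether would not tolerate, and without free alkoxide, which would endanger the esters and the α-methylene lactone.

**Compound list**
1 | (R)-2-(2,2-dimethyl-1,3-dioxolan-4-yl)ethanol | OCC[C@@H]1COC(C)(C)O1 | starting material
2 | (R)-4-(2-iodoethyl)-2,2-dimethyl-1,3-dioxolane | ICC[C@@H]1COC(C)(C)O1 | intermediate
3 | 2-[(tert-butyldimethylsilyl)oxy]-N-methoxy-N-methylacetamide | CON(C)C(=O)CO[Si](C)(C)C(C)(C)C | starting material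
4 | {2-[(R)-2,2-dimethyl-1,3-dioxolan-4-yl]ethyl}lithium | [Li]CC[C@@H]1COC(C)(C)O1 | intermediate
5 | 1-[(tert-butyldimethylsilyl)oxy]-4-[(R)-2,2-dimethyl-1,3-dioxolan-4-yl]butan-2-one | CC(C)(C)[Si](C)(C)OCC(=O)CC[C@@H]1COC(C)(C)O1 | intermediate
6 | alkylidene carbene derived from 5 (C=O replaced by C=C:) | [C]=C(CO[Si](C)(C)C(C)(C)C)CC[C@@H]1COC(C)(C)O1 | intermediate
7 | tert-butyl{[(5S)-2,2-dimethyl-1,3-dioxaspiro[4.4]non-6-en-7-yl]methoxy}dimethylsilane | CC(C)(C)[Si](C)(C)OCC1=C[C@]2(COC(C)(C)O2)CC1 | intermediate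
8 | [(5S)-2,2-dimethyl-1,3-dioxaspiro[4.4]non-6-en-7-yl]methanol | OCC1=C[C@]2(COC(C)(C)O2)CC1 | intermediate
9 | [(5S)-2,2-dimethyl-1,3-dioxaspiro[4.4]non-6-en-7-yl]methyl methyl carbonate | COC(=O)OCC1=C[C@]2(COC(C)(C)O2)CC1 | intermediate
10 | methyl 2-[(5S)-2,2-dimethyl-1,3-dioxaspiro[4.4]non-6-en-7-yl]acetate | COC(=O)CC1=C[C@]2(COC(C)(C)O2)CC1 | intermediate
11 | methyl 2-diazo-2-[(5S)-2,2-dimethyl-1,3-dioxaspiro[4.4]non-6-en-7-yl]acetate | COC(=O)C(=[N+]=[N-])C1=C[C@]2(COC(C)(C)O2)CC1 | intermediate
12 | 2-(trimethylsilyloxy)buta-1,3-diene | C=CC(=C)O[Si](C)(C)C | starting material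
13 | methyl (1R,2S)-1-[(5S)-2,2-dimethyl-1,3-dioxaspiro[4.4]non-6-en-7-yl]-2-ethenyl-2-(trimethylsilyloxy)cyclopropane-1-carboxylate | COC(=O)[C@]3(C[C@]3(O[Si](C)(C)C)C=C)C1=C[C@]2(COC(C)(C)O2)CC1 | intermediate
14 | methyl 4β,15-(isopropylidenedioxy)-8-(trimethylsilyloxy)-11,12,13-trinorguaia-1(10),7-dien-14-oate (5α-H) | COC(=O)C1=C2CC[C@@]3(COC(C)(C)O3)[C@@H]2CC=C(O[Si](C)(C)C)C1 | intermediate
15 | 4β,15-(isopropylidenedioxy)-8-(trimethylsilyloxy)-11,12,13-trinorguaia-1(10),7-dien-14-ol (5α-H) | OCC1=C2CC[C@@]3(COC(C)(C)O3)[C@@H]2CC=C(O[Si](C)(C)C)C1 | intermediate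
16 | 4β,15-(isopropylidenedioxy)-8-(trimethylsilyloxy)-11,12,13-trinorguaia-1(10),7-dien-14-al (5α-H) | O=CC1=C2CC[C@@]3(COC(C)(C)O3)[C@@H]2CC=C(O[Si](C)(C)C)C1 | intermediate
17 | 4β,15-(isopropylidenedioxy)-8-oxo-11,12,13-trinorguaia-1(10),6-dien-14-al (5α-H) | O=CC1=C2CC[C@@]3(COC(C)(C)O3)[C@@H]2C=CC(=O)C1 | intermediate
18 | 4β,15-dihydroxy-8-oxo-11,12,13-trinorguaia-1(10),6-dien-14-al (5α-H) | O=CC1=C2CC[C@@](O)(CO)[C@@H]2C=CC(=O)C1 | intermediate
19 | 4β,14-epoxy-14,15-dihydroxy-11,12,13-trinorguaia-6,9-dien-8-one (1α,5α-H) | C1=CC(=O)C=C2C(O)O[C@@]3(CO)CC[C@@H]2[C@@H]13 | intermediate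
20 | 4β,14-epoxy-15-hydroxy-14-methoxy-11,12,13-trinorguaia-6,9-dien-8-one (1α,5α-H) | C1=CC(=O)C=C2C(OC)O[C@@]3(CO)CC[C@@H]2[C@@H]13 | intermediate
21 | 15-(tert-butyldimethylsilyloxy)-4β,14-epoxy-14-methoxy-11,12,13-trinorguaia-6,9-dien-8-one (1α,5α-H) | C1=CC(=O)C=C2C(OC)O[C@@]3(CO[Si](C)(C)C(C)(C)C)CC[C@@H]2[C@@H]13 | intermediate
22 | 7-iodo derivative of 21 | C1=C(I)C(=O)C=C2C(OC)O[C@@]3(CO[Si](C)(C)C(C)(C)C)CC[C@@H]2[C@@H]13 | intermediate
23 | ethynyltrimethylsilane | C#C[Si](C)(C)C | starting material
24 | 7-[(trimethylsilyl)ethynyl] derivative of 21 | C1=C(C#C[Si](C)(C)C)C(=O)C=C2C(OC)O[C@@]3(CO[Si](C)(C)C(C)(C)C)CC[C@@H]2[C@@H]13 | intermediate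
25 | 6α-(pinacolboryl)-7β-[(trimethylsilyl)ethynyl] 9-en-8-one (6β,7α-H) | CC1(C)OB(OC1(C)C)[C@H]4[C@H](C#C[Si](C)(C)C)C(=O)C=C2C(OC)O[C@@]3(CO[Si](C)(C)C(C)(C)C)CC[C@@H]2[C@@H]43 | intermediate
26 | 6α-hydroxy-7β-[(trimethylsilyl)ethynyl] 9-en-8-one (6β,7α-H) | O[C@H]1[C@H](C#C[Si](C)(C)C)C(=O)C=C2C(OC)O[C@@]3(CO[Si](C)(C)C(C)(C)C)CC[C@@H]2[C@@H]13 | intermediate
27 | 9α-hydroperoxy-6α-hydroxy-7β-[(trimethylsilyl)ethynyl] 8-ketone (10α-H) | O[C@H]1[C@H](C#C[Si](C)(C)C)C(=O)[C@@H](OO)[C@@H]2C(OC)O[C@@]3(CO[Si](C)(C)C(C)(C)C)CC[C@@H]2[C@@H]13 | intermediate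
28 | 6α,9α-dihydroxy-7β-[(trimethylsilyl)ethynyl] 8-ketone (10α-H) | O[C@H]1[C@H](C#C[Si](C)(C)C)C(=O)[C@@H](O)[C@@H]2C(OC)O[C@@]3(CO[Si](C)(C)C(C)(C)C)CC[C@@H]2[C@@H]13 | intermediate
29 | 7β-ethynyl-6α,9α-dihydroxy 8-ketone | O[C@H]1[C@H](C#C)C(=O)[C@@H](O)[C@@H]2C(OC)O[C@@]3(CO[Si](C)(C)C(C)(C)C)CC[C@@H]2[C@@H]13 | intermediate
30 | 15-(tert-butyldimethylsilyloxy)-4β,14-epoxy-9α-hydroxy-14-methoxy-8-oxoguai-11(13)-en-12,6α-olide (1α,5α,7α,10α-H) | C=C1C(=O)O[C@H]2[C@H]1C(=O)[C@@H](O)[C@@H]1C(OC)O[C@@]3(CO[Si](C)(C)C(C)(C)C)CC[C@@H]1[C@@H]23 | intermediate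
31 | 9α-acetate of 30 | C=C1C(=O)O[C@H]2[C@H]1C(=O)[C@@H](OC(C)=O)[C@@H]1C(OC)O[C@@]3(CO[Si](C)(C)C(C)(C)C)CC[C@@H]1[C@@H]23 | intermediate
32 | 9α-acetoxy-8β-hydroxy lactone (8α-H) | C=C1C(=O)O[C@H]2[C@H]1[C@H](O)[C@@H](OC(C)=O)[C@@H]1C(OC)O[C@@]3(CO[Si](C)(C)C(C)(C)C)CC[C@@H]1[C@@H]23 | intermediate
33 | angelic acid, (Z)-2-methylbut-2-enoic acid | C/C=C(/C)C(=O)O | starting material
34 | 9α-acetoxy-8β-angeloyloxy lactone methyl acetal | C=C1C(=O)O[C@H]2[C@H]1[C@H](OC(=O)/C(C)=C\C)[C@@H](OC(C)=O)[C@@H]1C(OC)O[C@@]3(CO[Si](C)(C)C(C)(C)C)CC[C@@H]1[C@@H]23 | intermediate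
35 | 15-O-(tert-butyldimethylsilyl) ether of the target | C=C1C(=O)O[C@H]2[C@H]1[C@H](OC(=O)/C(C)=C\C)[C@@H](OC(C)=O)C1=CO[C@@]3(CO[Si](C)(C)C(C)(C)C)CC[C@@H]1[C@@H]23 | intermediate
36 | CNP0073339.2, 9α-acetoxy-8β-angeloyloxy-4β,14-epoxy-15-hydroxyguaia-10(14),11(13)-dien-12,6α-olide (1α,5α,7α-H) | C=C1C(=O)O[C@H]2[C@H]1[C@H](OC(=O)/C(C)=C\C)[C@@H](OC(C)=O)C1=CO[C@@]3(CO)CC[C@@H]1[C@@H]23 | target

Total step count: 23. Longest linear sequence: 23 steps (1 → 36). Compounds 3, 12, 23 and 33 are bought.

**Steps most likely to fail**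

Step 11. The cascade may stall before the C1=C10 double bond has moved. It may also be diverted by reversible addition of methanol or of the C15 hydroxyl to the electron-poor double bonds of the cross-conjugated dienone. The fallback moves the double bond before C6=C7 exists and sets out from 15.
- MnO2 in CH2Cl2 oxidises only the allylic alcohol, so enal 16 is isolated.
- TsOH in MeOH then acts on a plain β,γ-unsaturated ketone. It should give 4β,14-epoxy-15-hydroxy-14-methoxy-11,12,13-trinorguai-9-en-8-one F1.
- t-BuMe2SiCl/imidazole gives its 15-silyl ether F2.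
- LiN(i-Pr)2 and Me3SiCl at −78 °C can only deprotonate C7, because C9 is olefinic. This gives the cross-conjugated 8-(trimethylsilyloxy)-7,9-diene F3.
- Saegusa–Ito oxidation with Pd(OAc)2 in MeCN installs C6=C7 and returns to the route at 21.

Step 15. Borylcupration of the alkyne, base-induced propargyl-to-allenyl isomerisation at C7 or β-elimination during the oxidation may compete with the conjugate borylation. The fallback brings in O6 as an electrophile-free oxygen nucleophile and sets out from 24.
- Weitz–Scheffer epoxidation with t-BuOOH and benzyltrimethylammonium hydroxide should attack only the unhindered C6=C7 bond, from the α face. It should give the 6α,7α-epoxy ketone F4.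
- SmI2 in THF/MeOH at −78 °C cleaves the C7–O bond next to the ketone. Protonation of the samarium enolate then returns to the route at 26.

Step 22. The Lewis acid may ionise the newly formed allylic C9 acetate (Ferrier-type loss). Alternatively, removal of H-10, which the bridged framework holds close to the plane of the oxocarbenium ion, may be too slow. The fallback replaces the ionic elimination by a thermal syn-elimination and sets out from 34.
- PhSH with BF3·OEt2 at −78 °C exchanges methoxy for sulfur to give the 14-phenylthio acetal F5.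
- m-CPBA at −78 °C gives the sulfoxide F6.
- Heating in toluene in the presence of P(OMe)3 expels the sulfenic acid and returns to the route at 35.

Further compounds
F1 | step 11 | 4β,14-epoxy-15-hydroxy-14-methoxy-11,12,13-trinorguai-9-en-8-one (1α,5α-H) | C1CC(=O)C=C2C(OC)O[C@@]3(CO)CC[C@@H]2[C@@H]13
F2 | step 11 | 15-O-(tert-butyldimethylsilyl) ether of F1 | C1CC(=O)C=C2C(OC)O[C@@]3(CO[Si](C)(C)C(C)(C)C)CC[C@@H]2[C@@H]13
F3 | step 11 | 15-(tert-butyldimethylsilyloxy)-4β,14-epoxy-14-methoxy-8-(trimethylsilyloxy)-11,12,13-trinorguaia-7,9-diene | C1C=C(O[Si](C)(C)C)C=C2C(OC)O[C@@]3(CO[Si](C)(C)C(C)(C)C)CC[C@@H]2[C@@H]13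
F4 | step 15 | 6α,7α-epoxide of 24 | O1[C@H]2[C@]1(C#C[Si](C)(C)C)C(=O)C=C3C(OC)O[C@@]4(CO[Si](C)(C)C(C)(C)C)CC[C@@H]3[C@@H]24
F5 | step 22 | 14-phenylthio analogue of 34 | C=C1C(=O)O[C@H]2[C@H]1[C@H](OC(=O)/C(C)=C\C)[C@@H](OC(C)=O)[C@@H]1C(Sc4ccccc4)O[C@@]3(CO[Si](C)(C)C(C)(C)C)CC[C@@H]1[C@@H]23
F6 | step 22 | 14-phenylsulfinyl analogue of 34 | C=C1C(=O)O[C@H]2[C@H]1[C@H](OC(=O)/C(C)=C\C)[C@@H](OC(C)=O)[C@@H]1C(S(=O)c4ccccc4)O[C@@]3(CO[Si](C)(C)C(C)(C)C)CC[C@@H]1[C@@H]23
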